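The cyclopentenone ring carries no substituent at C10, the CH between the C9 carbonyl and C11. Removing that carbon leaves a trans-2,3-disubstituted cyclobutanone (ring atoms C9, C8, C12, C11) that already holds both side chains, the C8 and C12 stereocentres and the silyl-protected C15 carbinol. The key step puts C10 back from trimethylsilyldiazomethane under Sc(OTf)3 catalysis. In one operation it forms C9–C10 and C10–C11, enlarges the four-membered ring to the five-membered ring and leaves a C9=C10 silyl enol ether, from which the C10=C11 enone follows by dehydrosilylation. The cyclobutanone comes from an auxiliary-controlled keteniminium–diene [2+2] cycloaddition.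

Key step: step 5

Remark on numbering: atoms are numbered as in prostanoic acid (C1 carboxyl, C8 and C12 ring carbons bearing the chains, C9 carbonyl, C15 carbinol).

Assumption: the facial sense of the C2-symmetric amine is assigned from a steric model (see step 4), not from a known result; if it proves opposite, the commercial (2R,5R)-amine replaces 7 and nothing else changes.

Step 1
Reactants: 1 (S)-oct-1-yn-3-ol
Product: 2 (S)-tert-butyldimethyl(oct-1-yn-3-yloxy)silane
Conditions: TBSCl, imidazole, DMF, 0 °C → rt
Reagents that add atoms: tert-butyldimethylsilyl chloride (TBSCl), CC(C)(C)[Si](C)(C)Cl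
Why: Imidazole-promoted O-silylation of a secondary alcohol forms only the O–Si bond, so the C15 (S) configuration bought with 1 is carried unchanged.

Step 2
Reactants: 2 (S)-tert-butyldimethyl(oct-1-yn-3-yloxy)silane; 3 vinyl bromide
Product: 5 tert-butyl{[(3E,5S)-deca-1,3-dien-5-yl]oxy}dimethylsilane, via alkenylzirconocene chloride 4 (not isolated)
Conditions: Cp2Zr(H)Cl, THF, rt; then vinyl bromide (1 M in THF), Pd(PPh3)4 (5 mol %), ZnCl2 (0.3 equiv), 0 °C → rt
Reagents that add atoms: vinyl bromide (3), C=CBr; Cp2Zr(H)Cl, [H][Zr](Cl)(C1C=CC=C1)C1C=CC=C1 (zirconocene chloride unit of 4 only; only its hydrogen stays in 5)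
Why: Hydrozirconation adds Zr–H syn across the terminal alkyne with zirconium on C13, which fixes the C13=C14 E geometry, and the Negishi-type alkenyl–alkenyl coupling (oxidative addition of vinyl bromide to zerovalent palladium, zinc-assisted transmetalation, reductive elimination) forms C12–C13 with retention, the silyl ether and C15 not being involved.

Step 3
Reactants: 6 monomethyl azelate; 7 (2S,5S)-2,5-dimethylpyrrolidine
Product: 9 methyl 9-[(2S,5S)-2,5-dimethylpyrrolidin-1-yl]-9-oxononanoate, via acid chloride 8 (not isolated)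
Conditions: (COCl)2, DMF (cat.), CH2Cl2, 0 °C → rt, concentrate; then 7, Et3N, CH2Cl2, 0 °C → rt
Reagents that add atoms: oxalyl chloride, O=C(Cl)C(Cl)=O (supplies only the chlorine of 8; none of its atoms stays in 9)
Why: Acyl chloride formation at the free acid terminus (the methyl ester is inert) followed by N-acylation is the dependable way to acylate this hindered secondary amine, and its two stereocentres are not touched.

Step 4
Reactants: 9 methyl 9-[(2S,5S)-2,5-dimethylpyrrolidin-1-yl]-9-oxononanoate; 5 tert-butyl{[(3E,5S)-deca-1,3-dien-5-yl]oxy}dimethylsilane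
Product: 13 trans-cyclobutanone methyl 7-[(1R,2R)-2-[(1E,3S)-3-(tert-butyldimethylsilyloxy)oct-1-en-1-yl]-4-oxocyclobutyl]heptanoate, via keteniminium triflate 10 (not isolated), via cis-cyclobutaniminium triflate 11 (not isolated), via cis-cyclobutanone 12 (not isolated)
Conditions: Tf2O, 2,4,6-collidine (added slowly), CH2Cl2, −30 °C → 40 °C (9 in slight excess, 5 limiting); then aq. NaHCO3, rt → 40 °C; then DBU (0.2 equiv), CH2Cl2, rt
Reagents that add atoms: water, O (the C9 carbonyl oxygen); triflic anhydride, O=S(=O)(OS(=O)(=O)C(F)(F)F)C(F)(F)F (triflate counter-ion of 10 and 11 only)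
Why: In this keteniminium–alkene [2+2] cycloaddition the iminium carbon of 10 (C9) bonds to the terminal diene carbon C11 and C8 closes on C12 of the developing allyl cation, so only the terminal alkene reacts and the 2-alkyl-3-alkenyl pattern results; the diene should approach C9 on the face opposite the C8 chain and, on that face, on the side remote from the pyrrolidine methyl group, with the C13 arm turned outwards, which sets C12 as R in the cis adduct 11 (8S,12R), and after hydrolysis DBU equilibrates the enolisable C8 to the more stable trans ketone 13 (8R,12R) without touching C12.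

Step 5
Reactants: 13 trans-cyclobutanone methyl 7-[(1R,2R)-2-[(1E,3S)-3-(tert-butyldimethylsilyloxy)oct-1-en-1-yl]-4-oxocyclobutyl]heptanoate; 14 trimethylsilyldiazomethane
Product: 17 enol silane methyl 7-[(1R,5R)-5-[(1E,3S)-3-(tert-butyldimethylsilyloxy)oct-1-en-1-yl]-2-(trimethylsilyloxy)cyclopent-2-en-1-yl]heptanoate, via diazonium betaine 15 (not isolated), via C10-silyl ketone 16 (not isolated)
Conditions: Sc(OTf)3 (10 mol %), TMSCHN2 (2 M in hexanes, 1.3 equiv), toluene, −78 °C → 0 °C; Et3N quench, filtration through Et3N-deactivated silica, used at once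
Reagents that add atoms: trimethylsilyldiazomethane (14), C[Si](C)(C)C=[N+]=[N-]
Why: Sc(OTf)3 activates the strained C9 carbonyl, the diazo carbon of 14 adds to it to give betaine 15, and loss of N2 is coupled to a 1,2-shift of C11 from C9 to the new carbon C10, which forms C9–C10 and C10–C11 and gives silyl ketone 16; a 1,3-shift of silicon from C10 to oxygen then gives enol silane 17 with the double bond fixed at C9=C10. The closest known reaction type is the Lewis-acid-catalysed, Tiffeneau–Demjanov-type homologation of cyclobutanones with trimethylsilyldiazomethane, which is established for this ketone class. The five-membered ring is not closed by a cyclisation; it arises by one-carbon enlargement of the four-membered ring through the 1,2-alkyl shift, driven by release of cyclobutanone strain. No stereocentre is created in 17 (C9 and C10 end as sp2 carbons), the migrating C11 is a CH2, and C8 and C12 are not involved, so the trans arrangement set in step 4 is carried through. The selectivity needed is migration of C11 over the more substituted C8: the bulky Me3Si group on the diazo carbon turns away from the C8 chain, which places the C9–C11 bond anti to the departing N2, so the less hindered carbon should migrate. Single homologation is secured because the cyclobutanone is far more electrophilic than a cyclopentanone and the product is masked as the enol silane; placing this step before the enone exists also keeps the diazo compound away from a conjugate acceptor.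

Step 6
Reactants: 17 enol silane methyl 7-[(1R,5R)-5-[(1E,3S)-3-(tert-butyldimethylsilyloxy)oct-1-en-1-yl]-2-(trimethylsilyloxy)cyclopent-2-en-1-yl]heptanoate
Product: 18 methyl 7-[(1R,2S)-2-[(1E,3S)-3-(tert-butyldimethylsilyloxy)oct-1-en-1-yl]-5-oxocyclopent-3-en-1-yl]heptanoate
Conditions: Pd(OAc)2 (1.1 equiv), MeCN, rt
Reagents that add atoms: none
Why: In this Saegusa–Ito oxidation the enol silane gives a C10-bound divalent palladium enolate whose only β-hydrogens lie on C11, so β-hydride elimination can place the double bond only at C10=C11, while the neutral medium spares C8 and C12 and the C15 silyl ether (chosen over the final acetate, which palladium could ionise or transpose).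

Step 7
Reactants: 18 methyl 7-[(1R,2S)-2-[(1E,3S)-3-(tert-butyldimethylsilyloxy)oct-1-en-1-yl]-5-oxocyclopent-3-en-1-yl]heptanoate
Product: 19 15-hydroxy methyl ester methyl 7-[(1R,2S)-2-[(1E,3S)-3-hydroxyoct-1-en-1-yl]-5-oxocyclopent-3-en-1-yl]heptanoate
Conditions: HF·pyridine, pyridine, THF, 0 °C → rt
Reagents that add atoms: none
Why: Buffered fluoride cleavage of the secondary silyl ether breaks only the O–Si bond and is non-basic, so the base-sensitive 4,5-disubstituted cyclopentenone, the methyl ester and the C15 configuration are preserved.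

Step 8
Reactants: 19 15-hydroxy methyl ester methyl 7-[(1R,2S)-2-[(1E,3S)-3-hydroxyoct-1-en-1-yl]-5-oxocyclopent-3-en-1-yl]heptanoate
Product: 20 15-hydroxy acid 7-[(1R,2S)-2-[(1E,3S)-3-hydroxyoct-1-en-1-yl]-5-oxocyclopent-3-en-1-yl]heptanoic acid
Conditions: pig liver esterase, pH 7 phosphate buffer, acetone (co-solvent), 30 °C; citric acid to pH 4, extraction
Reagents that add atoms: water, O
Why: Enzymatic ester hydrolysis at neutral pH, a known way to unmask prostaglandin methyl esters, avoids hydroxide, which would move the enone double bond to C8=C12 or epimerise C8.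

Step 9
Reactants: 20 15-hydroxy acid 7-[(1R,2S)-2-[(1E,3S)-3-hydroxyoct-1-en-1-yl]-5-oxocyclopent-3-en-1-yl]heptanoic acid
Product: 22 CNP0281518.1 (the 15-acetoxy acid 7-[(1R,2S)-2-[(1E,3S)-3-acetoxyoct-1-en-1-yl]-5-oxocyclopent-3-en-1-yl]heptanoic acid), via C1 mixed anhydride 21 (not isolated)
Conditions: Ac2O (excess), pyridine, CH2Cl2, 0 °C → rt; then H2O–pyridine, rt; cold aq. citric acid work-up
Reagents that add atoms: acetic anhydride, CC(=O)OC(C)=O; water, O
Why: Pyridine-mediated O-acetylation of the C15 alcohol leaves the C15–O bond intact (retention), and the carboxyl, carried for a time as mixed anhydride 21, is returned by the aqueous pyridine quench, which hydrolyses an anhydride far faster than a secondary acetate.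

Compound list
1 | (S)-oct-1-yn-3-ol | CCCCC[C@@H](C#C)O | starting material
2 | (S)-tert-butyldimethyl(oct-1-yn-3-yloxy)silane | CCCCC[C@@H](C#C)O[Si](C)(C)C(C)(C)C | intermediate
3 | vinyl bromide (bromoethene) | C=CBr | starting material
4 | chlorobis(cyclopentadienyl)[(1E,3S)-3-(tert-butyldimethylsilyloxy)oct-1-en-1-yl]zirconium (cyclopentadienyl rings drawn σ-bonded) | CCCCC[C@@H](/C=C/[Zr](Cl)(C1C=CC=C1)C1C=CC=C1)O[Si](C)(C)C(C)(C)C | intermediate
5 | tert-butyl{[(3E,5S)-deca-1,3-dien-5-yl]oxy}dimethylsilane | CCCCC[C@@H](/C=C/C=C)O[Si](C)(C)C(C)(C)C | intermediate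
6 | monomethyl azelate (9-methoxy-9-oxononanoic acid) | COC(=O)CCCCCCCC(=O)O | starting material
7 | (2S,5S)-2,5-dimethylpyrrolidine | C[C@H]1CC[C@H](C)N1 | starting material
8 | methyl 9-chloro-9-oxononanoate | COC(=O)CCCCCCCC(=O)Cl | intermediate
9 | methyl 9-[(2S,5S)-2,5-dimethylpyrrolidin-1-yl]-9-oxononanoate | COC(=O)CCCCCCCC(=O)N1[C@@H](C)CC[C@@H]1C | intermediate
10 | keteniminium triflate: (2S,5S)-1-[9-methoxy-9-oxonon-1-en-1-ylidene]-2,5-dimethylpyrrolidinium trifluoromethanesulfonate | COC(=O)CCCCCCC=C=[N+]1[C@@H](C)CC[C@@H]1C.[O-]S(=O)(=O)C(F)(F)F | intermediate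
11 | cis-cyclobutaniminium triflate (8S,12R,15S; iminium at C9 with the (2S,5S)-dimethylpyrrolidine) | CCCCC[C@@H](/C=C/[C@H]1CC(=[N+]2[C@@H](C)CC[C@@H]2C)[C@H]1CCCCCCC(=O)OC)O[Si](C)(C)C(C)(C)C.[O-]S(=O)(=O)C(F)(F)F | intermediate
12 | cis-cyclobutanone methyl 7-[(1S,2R)-2-[(1E,3S)-3-(tert-butyldimethylsilyloxy)oct-1-en-1-yl]-4-oxocyclobutyl]heptanoate | CCCCC[C@@H](/C=C/[C@H]1CC(=O)[C@H]1CCCCCCC(=O)OC)O[Si](C)(C)C(C)(C)C | intermediate
13 | trans-cyclobutanone methyl 7-[(1R,2R)-2-[(1E,3S)-3-(tert-butyldimethylsilyloxy)oct-1-en-1-yl]-4-oxocyclobutyl]heptanoate | CCCCC[C@@H](/C=C/[C@H]1CC(=O)[C@@H]1CCCCCCC(=O)OC)O[Si](C)(C)C(C)(C)C | intermediate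
14 | trimethylsilyldiazomethane | C[Si](C)(C)C=[N+]=[N-] | starting material
15 | diazonium betaine (C9 alkoxide, drawn free of scandium, bearing the CH(SiMe3)N2+ group; C9 and C10 configurations not defined) | CCCCC[C@@H](/C=C/[C@H]1CC([O-])(C([N+]#N)[Si](C)(C)C)[C@@H]1CCCCCCC(=O)OC)O[Si](C)(C)C(C)(C)C | intermediate
16 | C10-silyl ketone methyl 7-[(1R,2R)-2-[(1E,3S)-3-(tert-butyldimethylsilyloxy)oct-1-en-1-yl]-5-oxo-4-(trimethylsilyl)cyclopentyl]heptanoate (C10 configuration not defined) | CCCCC[C@@H](/C=C/[C@H]1CC([Si](C)(C)C)C(=O)[C@@H]1CCCCCCC(=O)OC)O[Si](C)(C)C(C)(C)C | intermediate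
17 | enol silane methyl 7-[(1R,5R)-5-[(1E,3S)-3-(tert-butyldimethylsilyloxy)oct-1-en-1-yl]-2-(trimethylsilyloxy)cyclopent-2-en-1-yl]heptanoate | CCCCC[C@@H](/C=C/[C@H]1CC=C(O[Si](C)(C)C)[C@@H]1CCCCCCC(=O)OC)O[Si](C)(C)C(C)(C)C | intermediate
18 | methyl 7-[(1R,2S)-2-[(1E,3S)-3-(tert-butyldimethylsilyloxy)oct-1-en-1-yl]-5-oxocyclopent-3-en-1-yl]heptanoate | CCCCC[C@@H](/C=C/[C@H]1C=CC(=O)[C@@H]1CCCCCCC(=O)OC)O[Si](C)(C)C(C)(C)C | intermediate
19 | 15-hydroxy methyl ester, methyl 7-[(1R,2S)-2-[(1E,3S)-3-hydroxyoct-1-en-1-yl]-5-oxocyclopent-3-en-1-yl]heptanoate | CCCCC[C@@H](/C=C/[C@H]1C=CC(=O)[C@@H]1CCCCCCC(=O)OC)O | intermediate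
20 | 15-hydroxy acid, 7-[(1R,2S)-2-[(1E,3S)-3-hydroxyoct-1-en-1-yl]-5-oxocyclopent-3-en-1-yl]heptanoic acid | CCCCC[C@@H](/C=C/[C@H]1C=CC(=O)[C@@H]1CCCCCCC(=O)O)O | intermediate
21 | C1 mixed anhydride: acetic 7-[(1R,2S)-2-[(1E,3S)-3-acetoxyoct-1-en-1-yl]-5-oxocyclopent-3-en-1-yl]heptanoic anhydride | CCCCC[C@@H](/C=C/[C@H]1C=CC(=O)[C@@H]1CCCCCCC(=O)OC(C)=O)OC(C)=O | intermediate
22 | CNP0281518.1, 7-[(1R,2S)-2-[(1E,3S)-3-acetoxyoct-1-en-1-yl]-5-oxocyclopent-3-en-1-yl]heptanoic acid | CCCCC[C@@H](/C=C/[C@H]1C=CC(=O)[C@@H]1CCCCCCC(=O)O)OC(C)=O | target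

Total step count: 9. Longest linear sequence: 8 steps (steps 1, 2, 4, 5, 6, 7, 8, 9 from 1); step 3 is the one-step side branch.

Steps most likely to fail

Step 5. What may go wrong is migration of the substituted C8 in competition with C11, which would put the new carbon between C8 and C9, or incomplete carbon-to-oxygen silyl transfer, which would lose the regiochemical marking of C10. The fallback sets out from 13 and comes back at 17. Homologation of 13 with ethyl diazoacetate and BF3·OEt2 (CH2Cl2, −78 → 0 °C), a diazo ester whose adducts are known to migrate the less substituted ring carbon, would give the C10 ethoxycarbonyl β-keto ester F1. Krapcho dealkoxycarbonylation (NaCl, wet DMSO, 140 °C), which removes only the activated ester and leaves the C1 methyl ester, would give the 11-deoxy ketone F2 with C8 settling trans. Kinetic deprotonation at the unsubstituted C10 with lithium diisopropylamide and TMSCl present (THF, −78 °C) would then give 17.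

Step 4. What may go wrong is imperfect relay of the auxiliary's facial bias to C12 (leakage through the trans-selective pathway), or acid-promoted ionisation of the doubly allylic C15 silyl ether and oligomerisation of diene 5, which has to be the limiting component. The fallback sets out from 9 and comes back at 13. The same keteniminium 10 would be generated in the presence of excess buta-1,3-diene, a cheap partner with no ionisable allylic group, to give the cyclobutaniminium triflate F3. Hydrolysis (aq. NaHCO3) would give the cis vinyl ketone F4 and DBU equilibration the trans vinyl ketone F5. Olefin cross-metathesis of F5 with commercial (S)-oct-1-en-3-ol (CCCCC[C@@H](C=C)O, 3 equiv; second-generation Grubbs catalyst, CH2Cl2, 40 °C), a known way to attach the lower prostaglandin chain with E selectivity, would give the allylic alcohol F6. Any ring stereoisomer from imperfect facial control is then a diastereomer of F6 because of C15 and could be removed by chromatography. Silylation (TBSCl, imidazole, DMF) would give 13.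

Step 6. What may go wrong is migration of the new double bond to the C8=C12 position on a palladium hydride, engagement of the C13=C14 alkene by divalent palladium, or hydrolysis of the enol silane to the saturated ketone before oxidation. The fallback sets out from 17 and comes back at 18. Selenenylation of the enol silane with PhSeCl (CH2Cl2, −78 °C) would give the α-phenylseleno ketone F7, substituted at C10 only. Oxidation with H2O2 and pyridine (CH2Cl2, 0 °C → rt) and syn-elimination of the selenoxide, which can take a hydrogen only from C11, would give 18.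

Further compounds
F1 | step 5 | C10 ethoxycarbonyl β-keto ester, ethyl ester on the ring carbon between C9 and C11 of the 15-silyloxy methyl ester (C10 configuration not defined) | CCCCC[C@@H](/C=C/[C@H]1CC(C(=O)OCC)C(=O)[C@@H]1CCCCCCC(=O)OC)O[Si](C)(C)C(C)(C)C
F2 | step 5 | 11-deoxy ketone methyl 7-[(1R,2R)-2-[(1E,3S)-3-(tert-butyldimethylsilyloxy)oct-1-en-1-yl]-5-oxocyclopentyl]heptanoate | CCCCC[C@@H](/C=C/[C@H]1CCC(=O)[C@@H]1CCCCCCC(=O)OC)O[Si](C)(C)C(C)(C)C
F3 | step 4 | cis-2-(6-methoxycarbonylhexyl)-3-vinylcyclobutaniminium triflate of (2S,5S)-2,5-dimethylpyrrolidine | C=C[C@H]1CC(=[N+]2[C@@H](C)CC[C@@H]2C)[C@H]1CCCCCCC(=O)OC.[O-]S(=O)(=O)C(F)(F)F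
F4 | step 4 | cis vinyl ketone methyl 7-[(1S,2R)-2-ethenyl-4-oxocyclobutyl]heptanoate | C=C[C@H]1CC(=O)[C@H]1CCCCCCC(=O)OC
F5 | step 4 | trans vinyl ketone methyl 7-[(1R,2R)-2-ethenyl-4-oxocyclobutyl]heptanoate | C=C[C@H]1CC(=O)[C@@H]1CCCCCCC(=O)OC
F6 | step 4 | allylic alcohol methyl 7-[(1R,2R)-2-[(1E,3S)-3-hydroxyoct-1-en-1-yl]-4-oxocyclobutyl]heptanoate | CCCCC[C@@H](/C=C/[C@H]1CC(=O)[C@@H]1CCCCCCC(=O)OC)O
F7 | step 6 | α-phenylseleno ketone, C10-SePh derivative of the saturated C9 ketone (C10 configuration not defined) | CCCCC[C@@H](/C=C/[C@H]1CC([Se]c2ccccc2)C(=O)[C@@H]1CCCCCCC(=O)OC)O[Si](C)(C)C(C)(C)C
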